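The earlier runs and the new flask come from a simulation for substances that don't exist; noise was put on by code.

A closed, stirred vessel at constant volume and temperature receives the starting complex and the incoming ligand. The complex with one exchanged, the intermediate of two consecutive exchanges, rises and then falls. Along the way the incoming ligand can slip reversibly into its dormant form, the complex with one exchanged can turn reversibly into its isomer, and the leaving ligand can take starting complex to side product.

| setting | amber | green | teal | flask |
|---|---|---|---|---|
| starting complex | 13 mM | 30 mM | 20 mM | 20 mM |
| incoming ligand | 1.2 equiv | 1.2 equiv | 1.8 equiv | 1.20 equiv |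
| remark | run made earlier | run made earlier | run made earlier |  |
| time |  |  |  | 2.5 d |

| run | time / d | complex with one exchanged / % |
|---|---|---|
| amber | 0.0278 | 10.4 |
| amber | 0.0833 | 12.7 |
| amber | 0.208 | 10.8 |
| amber | 0.500 | 9.8 |
| amber | 1.25 | 8.2 |
| amber | 3.00 | 4.0 |
| green | 0.0278 | 14.8 |
| green | 0.0833 | 12.9 |
| green | 0.208 | 9.6 |
| green | 0.500 | 6.7 |
| green | 1.25 | 3.6 |
| green | 3.00 | 2.2 |
| teal | 0.0278 | 16.0 |
| teal | 0.104 | 12.3 |
| teal | 0.333 | 7.1 |
| teal | 1.04 | 2.2 |
| teal | 3.00 | 0.1 |

(each reading ± 0.3 percentage points)

- the numbers in the tables scatter by 0.3 percentage points (one standard deviation)
- steps thought possible: starting complex + incoming ligand -> leaving ligand + complex with one exchanged; complex with one exchanged + incoming ligand -> leaving ligand + complex with two exchanged; incoming ligand <-> dormant form; leaving ligand + starting complex -> side product; complex with one exchanged <-> isomer of the product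

- the moment within 2.5 d at which there is most complex with one exchanged
- the amount of complex with one exchanged, in percent of the starting complex charged, at that time
- earliest time at which at least nineteen twentieths of that best amount are there
- latest time at which they still are, in d

The bench rule for steps with two partners says that, at fixed equivalents, time multiplied by strength of the charge stays constant and the curve of fractions keeps its height. Amber's highest reading, at 0.0833 d, scales to 1.30 h in the flask; green's, its first at 0.0278 d, scales to 1.00 h. The flask's peak is reckoned between them.

Height is where the rule stops. Green reads 14.8% against amber's 12.7%, higher by 2.1 percentage points with a scatter of 0.3 points. The passages to dormant form and isomer each take one species, and such clocks stay put while, at fixed equivalents, a stronger charge speeds up the exchanges. So the height gets its own number: 0.183, the height exponent, which is the logarithm of the height ratio over the logarithm of the strength ratio. The flask has 1.54 times amber's strength, so its peak is reckoned at 13.7% of the charge.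

The forecast gives 13.8% at 1.2 h, open from 0.75 h to 0.08 d, and calls these “rough estimates, since no reading falls close to the peak”.

The flask peaks at 14.2% at 1.11 h, and the window asked for runs from 0.704 h to 0.0753 d.

    starting complex + incoming ligand → leaving ligand + complex with one exchanged (k = 0.00570 L mol⁻¹ s⁻¹)
    complex with one exchanged + incoming ligand → leaving ligand + complex with two exchanged (k = 0.0160 L mol⁻¹ s⁻¹)
    incoming ligand ⇌ dormant form (K = 1.50, k = 1.30 × 10⁻⁴ s⁻¹)
    leaving ligand + starting complex → side product (k = 0.00230 L mol⁻¹ s⁻¹)
    complex with one exchanged ⇌ isomer of the product (K = 1.60, k = 1.40 × 10⁻⁴ s⁻¹)

The exponent's height stands 0.50 points below the flask's value. A neighbouring flask keeps the starting complex and takes 4.80 equiv of incoming ligand, 4.00 times the flask's charge. The exponent was read with both charges moving together, and here the ligand moves by itself. Starting from the flask's peak, it gives 18.3% for the neighbour. The neighbour's peak is 18.7%.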